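**Strategy.** Opening the hemiketal at C1 (germacrane numbering) reveals a cyclodec-5-en-1-one: the C1 ketone and the C5=C6 enol-lactone double bond of the ten-membered ring C1–C10. This is the retron of an anionic oxy-Cope ring expansion. Vinyllithium adds to the C1 ketone of a densely substituted cyclohexanone (ring C1, C6–C10; C6 carries oxygen and a propynyl group) and the alkoxide rearranges in the same flask. C1–C2 forms in the addition and C3–C4 in the [3,3] shift. The six-membered ring becomes the carbocycle, with a C4=C5=C6 siloxyallene of fixed helicity. Gold-catalysed transannular attack of the C1 carbonyl on C4 then closes the oxolane; the butenolide is annulated afterwards.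

Key step: step 6

Remark: locants C1–C15 in the text are germacrane locants of the target (C1 hemiketal carbon, C2–C3 oxolane CH2CH2, C4 quaternary C–O, C5=C6 enol-lactone alkene, C7=C11 butenolide alkene, C8 acyloxy carbon, C10 CH(CH3), C13 CH2OAc); systematic names of the six-membered precursors use their own ring locants.
Remark: 1 and 22 are assumed to be commercially available chiral building blocks.

Step 1
Reactants: 1 (S)-4-[(tert-butyldimethylsilyl)oxy]cyclohex-2-en-1-one
Product: 2 (4S,6S)-4-[(tert-butyldimethylsilyl)oxy]-6-methylcyclohex-2-en-1-one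
Conditions: LDA, THF, −78 °C; MeI, −78 → −40 °C
Reagents that add atoms: iodomethane CI
Why: Kinetic α′-deprotonation gives the cross-conjugated lithium enolate, which should be methylated mainly anti to the silyloxy group (enolate alkylation); this centre (later C10) is α to the ketone and is corrected by equilibration in step 5.

Step 2
Reactants: 2 (4S,6S)-4-[(tert-butyldimethylsilyl)oxy]-6-methylcyclohex-2-en-1-one
Product: 3 (4S,6S)-4-[(tert-butyldimethylsilyl)oxy]-2-iodo-6-methylcyclohex-2-en-1-one
Conditions: I2, pyridine, CH2Cl2, 0 → 25 °C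
Reagents that add atoms: iodine II
Why: Johnson α-iodination (conjugate addition of pyridine, iodination of the enolate, elimination) functionalises the enone α-carbon, the future C6.

Step 3
Reactants: 3 (4S,6S)-4-[(tert-butyldimethylsilyl)oxy]-2-iodo-6-methylcyclohex-2-en-1-one; 4 propyne
Product: 5 (4S,6S)-4-[(tert-butyldimethylsilyl)oxy]-6-methyl-2-(prop-1-yn-1-yl)cyclohex-2-en-1-one
Conditions: Pd(PPh3)2Cl2 (3 mol %), CuI (6 mol %), i-Pr2NH, THF, 0 → 25 °C
Reagents that add atoms: none
Why: Sonogashira coupling of the α-iodoenone with propyne attaches C5, C4 and C15 to C6.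

Step 4
Reactants: 5 (4S,6S)-4-[(tert-butyldimethylsilyl)oxy]-6-methyl-2-(prop-1-yn-1-yl)cyclohex-2-en-1-one
Product: 6 (2R,3R,4S,6S)-4-[(tert-butyldimethylsilyl)oxy]-2,3-dihydroxy-6-methyl-2-(prop-1-yn-1-yl)cyclohexan-1-one
Conditions: OsO4 (5 mol %), NMO, citric acid, t-BuOH/H2O, 25 °C
Reagents that add atoms: osmium tetroxide O=[Os](=O)(=O)=O; N-methylmorpholine N-oxide C[N+]1([O-])CCOCC1
Why: Upjohn syn-dihydroxylation should take place at the enone alkene (the alkyne is slower) on the face anti to the allylic C8 silyloxy group (Kishi's rule), setting C6 and C7 as a cis-diol trans to OTBS.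

Step 5
Reactants: 6 (2R,3R,4S,6S)-4-[(tert-butyldimethylsilyl)oxy]-2,3-dihydroxy-6-methyl-2-(prop-1-yn-1-yl)cyclohexan-1-one
Product: 8 silylene ketone with methyl cis to OTBS, via methyl-trans silylene ketone 7 (not isolated)
Conditions: t-Bu2Si(OTf)2, 2,6-lutidine, CH2Cl2, 0 °C; then DBU (0.3 equiv), 25 °C
Reagents that add atoms: di-tert-butylsilyl bis(trifluoromethanesulfonate) CC(C)(C)[Si](OS(=O)(=O)C(F)(F)F)(OS(=O)(=O)C(F)(F)F)C(C)(C)C
Why: The di-tert-butylsilylene bridges the cis tertiary/secondary diol, and DBU equilibrates the ketone α-centre C10 to the chair in which methyl and OTBS are both equatorial (cis); C6 carries no hydrogen, so β-elimination is not possible.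

Step 6
Reactants: 8 silylene ketone with methyl cis to OTBS; 9 vinyl bromide
Product: 12 ten-membered siloxyallenyl ketone, via tertiary 1-vinyl alkoxide 10 (not isolated), via potassium enolate 11 (not isolated)
Conditions: 9, t-BuLi (2 equiv), Et2O, −78 °C; add 8, THF, −78 °C; then t-BuOK, 18-crown-6, −78 → 25 °C; aq NH4Cl, −20 °C
Reagents that add atoms: none
Why: Vinyllithium should attack the C1 ketone axially, anti to the axial C6–O bond and away from the t-Bu2Si face (Felkin–Anh polar control), so that vinyl and the equatorial propynyl group are cis and gauche; after Li→K exchange the alkoxide undergoes a chair-like anionic oxy-Cope shift ([3,3], propargyl variant) in which C3 bonds to C4 as C1–C6 breaks, giving the enolate and the C4=C5=C6 siloxyallene. The closest known type is the tandem vinyl addition/anionic oxy-Cope ring expansion of 2-alkenyl- and 2-alkynylcyclohexanones to cyclodec-5-enones used for germacranes. No ring is closed by an exo or endo attack: the six-membered ring is enlarged by four atoms to the ten-membered carbocycle in the sigmatropic shift. The stereocentres at C1 and C6 disappear and their configuration is transferred suprafacially to the allene axis (C3 enters C4 on the face that C1 leaves), while C8 and C10 are untouched. The step needs 1,2-addition rather than enolisation or attack at silicon (−78 °C, hindered t-Bu2Si), the cis relationship of the two unsaturated groups (secured by the axial C6–O bond) and a concerted rather than fragmentative pathway (C6 carries no anion-stabilising group).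

Step 7
Reactants: 12 ten-membered siloxyallenyl ketone
Product: 13 bridged methyl ketal with cyclic silyl enol ether
Conditions: JohnPhosAu(MeCN)SbF6 (2 mol %), MeOH (5 equiv), 2,6-di-tert-butylpyridine (5 mol %), CH2Cl2, −20 °C
Reagents that add atoms: methanol CO
Why: Proposed new method: cationic gold(I) should coordinate the distal C4=C5 π bond of the siloxyallene, the C1 carbonyl oxygen adds 5-exo to C4 anti to gold from inside the ring (the C7 side), methanol captures the C1 oxocarbenium ion and protodeauration at C5 leaves the silyl enol ether, so that the allene axis is converted into the C4 stereocentre (R) and the (5E) alkene (the other face would demand a trans olefin in the nine-membered oxacycle) while C1 is fixed by the bridge; the closest known types are gold-catalysed intramolecular hydroalkoxylation of allenes with axis-to-centre chirality transfer and gold-catalysed alkoxycyclisation of carbonyl-tethered alkynes.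

Step 8
Reactants: 13 bridged methyl ketal with cyclic silyl enol ether; 14 acrylic anhydride
Product: 15 enol acrylate with O7 di-tert-butylfluorosilyl ether
Conditions: TBAT (1.05 equiv) added to 13 and 14 (2 equiv), THF, −78 °C
Reagents that add atoms: tetrabutylammonium difluorotriphenylsilicate CCCC[N+](CCCC)(CCCC)CCCC.F[Si-](F)(c1ccccc1)(c1ccccc1)c1ccccc1
Why: Fluoride should add to the strained dioxasilolane silicon and expel the enolate oxygen O6, the better leaving group, and the ammonium enolate is O-acylated by the anhydride at −78 °C before it can expel the β-oxygen at C4 (fluoride-mediated silyl enol ether cleavage and enolate O-acylation), the C5=C6 geometry being retained.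

Step 9
Reactants: 15 enol acrylate with O7 di-tert-butylfluorosilyl ether
Product: 16 enol acrylate C7 alcohol
Conditions: Et3N·3HF, THF, 0 °C
Reagents that add atoms: none
Why: The di-tert-butylfluorosilyl ether on O7 is more electrophilic at silicon than the secondary TBS ether on O8 and should be removed selectively as the difluorosilane (fluoride desilylation).

Step 10
Reactants: 16 enol acrylate C7 alcohol
Product: 17 enol acrylate C7 ketone
Conditions: Dess–Martin periodinane, NaHCO3, CH2Cl2, 0 → 25 °C
Reagents that add atoms: none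
Why: Dess–Martin oxidation of the secondary C7 alcohol under buffered, non-basic conditions gives the α-acyloxy enone without touching the ketal or enolising C8.

Step 11
Reactants: 17 enol acrylate C7 ketone
Product: 18 α-methylene-β-hydroxy enol lactone
Conditions: PMe3 (20 mol %), THF/t-BuOH, 25 °C
Reagents that add atoms: none
Why: Phosphine-catalysed intramolecular Morita–Baylis–Hillman reaction: PMe3 adds to the acrylate, the zwitterionic enolate closes the five-membered lactone by 5-exo-trig aldol addition of C11 to the C7 ketone, and the phosphine is lost; the new C7 carbinol centre is removed in step 12.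

Step 12
Reactants: 18 α-methylene-β-hydroxy enol lactone
Product: 20 13-acetoxy butenolide, via tertiary allylic acetate 19 (not isolated)
Conditions: Ac2O, DMAP, Et3N, CH2Cl2, 35 °C; then DABCO (30 mol %), THF, 50 °C
Reagents that add atoms: acetic anhydride CC(=O)OC(C)=O
Why: Acetylation of the tertiary Baylis–Hillman alcohol followed by DABCO-catalysed SN2′/SN2′ allylic transposition moves the acetate to C13 and the alkene to C7=C11, the fully conjugated ylidene butenolide being the thermodynamic isomer (isomerisation of Baylis–Hillman acetates).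

Step 13
Reactants: 20 13-acetoxy butenolide
Product: 21 C8 alcohol
Conditions: HF·pyridine, pyridine, THF, 25 °C
Reagents that add atoms: none
Why: Fluoride cleavage of the secondary TBS ether frees the C8 hydroxyl; acetate, enol lactone and methyl ketal should tolerate buffered HF·pyridine.

Step 14
Reactants: 21 C8 alcohol; 22 (S)-3-chloro-2-hydroxy-2-methylpropanoic acid
Product: 26 CNP0414417.1, via bis-silylated acid 23 (not isolated), via O-silyl acid chloride 24 (not isolated), via silylated ester methyl ketal 25 (not isolated)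
Conditions: 22, TMSCl, pyridine, CH2Cl2, 0 °C; (COCl)2, DMF (cat.), 0 °C; add 21, DMAP, 0 → 25 °C; then 0.5 M HCl, THF, 25 °C
Reagents that add atoms: water O
Why: Transient silylation allows the α-hydroxy acid to be converted into its acid chloride (the quaternary stereocentre cannot epimerise), DMAP-catalysed acylation esterifies the C8 hydroxyl, and dilute acid removes the TMS ether and hydrolyses the bridgehead methyl ketal through the ring-oxygen-stabilised oxocarbenium ion to the hemiketal, whose configuration at C1 is dictated by the bridge.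

**Compound list**

1 | (S)-4-[(tert-butyldimethylsilyl)oxy]cyclohex-2-en-1-one | O=C1C=C[C@@H](O[Si](C)(C)C(C)(C)C)CC1 | starting material
2 | (4S,6S)-4-[(tert-butyldimethylsilyl)oxy]-6-methylcyclohex-2-en-1-one (methyl trans to OTBS) | C[C@H]1C[C@H](O[Si](C)(C)C(C)(C)C)C=CC1=O | intermediate
3 | (4S,6S)-4-[(tert-butyldimethylsilyl)oxy]-2-iodo-6-methylcyclohex-2-en-1-one | C[C@H]1C[C@H](O[Si](C)(C)C(C)(C)C)C=C(I)C1=O | intermediate
4 | propyne | CC#C | starting material
5 | (4S,6S)-4-[(tert-butyldimethylsilyl)oxy]-6-methyl-2-(prop-1-yn-1-yl)cyclohex-2-en-1-one | C[C@H]1C[C@H](O[Si](C)(C)C(C)(C)C)C=C(C#CC)C1=O | intermediate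
6 | (2R,3R,4S,6S)-4-[(tert-butyldimethylsilyl)oxy]-2,3-dihydroxy-6-methyl-2-(prop-1-yn-1-yl)cyclohexan-1-one (cis-diol, both OH anti to OTBS) | C[C@H]1C[C@H](O[Si](C)(C)C(C)(C)C)[C@@H](O)[C@](O)(C#CC)C1=O | intermediate
7 | 2,3-O-(di-tert-butylsilylene) derivative of 6 (methyl still trans to OTBS) | C[C@H]1C[C@H](O[Si](C)(C)C(C)(C)C)[C@H]2O[Si](C(C)(C)C)(C(C)(C)C)O[C@@]2(C#CC)C1=O | intermediate
8 | 2,3-O-(di-tert-butylsilylene) derivative of the 6-epimer of 6 (6R; methyl cis to OTBS) | C[C@@H]1C[C@H](O[Si](C)(C)C(C)(C)C)[C@H]2O[Si](C(C)(C)C)(C(C)(C)C)O[C@@]2(C#CC)C1=O | intermediate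
9 | vinyl bromide | C=CBr | starting material
10 | lithium (then potassium) alkoxide from addition of vinyl to C1 of 8; vinyl cis to propynyl and trans to the silylene oxygens | C[C@@H]1C[C@H](O[Si](C)(C)C(C)(C)C)[C@H]2O[Si](C(C)(C)C)(C(C)(C)C)O[C@@]2(C#CC)[C@]1([O-])C=C.[Li+] | intermediate
11 | potassium C1 enolate of 12 | C[C@@H]1C[C@H](O[Si](C)(C)C(C)(C)C)[C@H]2O[Si](C(C)(C)C)(C(C)(C)C)OC2=[C@@]=C(C)CC=C1[O-].[K+] | intermediate
12 | ten-membered allenyl ketone: C1 ketone, C4=C5=C6 allene of the helicity shown, O6/O7 di-tert-butylsilylene, 8-OTBS, 10-methyl | C[C@@H]1C[C@H](O[Si](C)(C)C(C)(C)C)[C@H]2O[Si](C(C)(C)C)(C(C)(C)C)OC2=[C@@]=C(C)CCC1=O | intermediate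
13 | bridged methyl ketal: 1,4-epoxy, 1-OMe, (5E)-alkene, O6/O7 silylene (cyclic silyl enol ether), 8-OTBS | CC(C)(C)[Si]3(C(C)(C)C)O/C2=C/[C@@]1(C)CC[C@](OC)(O1)[C@H](C)C[C@H](O[Si](C)(C)C(C)(C)C)[C@H]2O3 | intermediate
14 | acrylic anhydride | C=CC(=O)OC(=O)C=C | starting material
15 | O6 enol acrylate, O7 di-tert-butylfluorosilyl ether of the bridged methyl ketal | C=CC(=O)O/C2=C/[C@@]1(C)CC[C@](OC)(O1)[C@H](C)C[C@H](O[Si](C)(C)C(C)(C)C)[C@H]2O[Si](F)(C(C)(C)C)C(C)(C)C | intermediate
16 | O6 enol acrylate with free C7 hydroxyl | C=CC(=O)O/C2=C/[C@@]1(C)CC[C@](OC)(O1)[C@H](C)C[C@H](O[Si](C)(C)C(C)(C)C)[C@H]2O | intermediate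
17 | O6 enol acrylate with C7 ketone | C=CC(=O)O/C2=C/[C@@]1(C)CC[C@](OC)(O1)[C@H](C)C[C@H](O[Si](C)(C)C(C)(C)C)C2=O | intermediate
18 | Baylis–Hillman lactone: 11(13)-methylene, 7-hydroxy, 6,12-enol lactone (C7 configuration not defined) | C=C1C(=O)O/C2=C/[C@@]3(C)CC[C@](OC)(O3)[C@H](C)C[C@H](O[Si](C)(C)C(C)(C)C)C12O | intermediate
19 | 7-O-acetate of 18 | C=C1C(=O)O/C2=C/[C@@]3(C)CC[C@](OC)(O3)[C@H](C)C[C@H](O[Si](C)(C)C(C)(C)C)C12OC(C)=O | intermediate
20 | 13-acetoxy ylidene butenolide with 1-OMe and 8-OTBS | CC(=O)OCC1=C2/C(=C\[C@@]3(C)CC[C@](OC)(O3)[C@H](C)C[C@@H]2O[Si](C)(C)C(C)(C)C)OC1=O | intermediate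
21 | 13-acetoxy ylidene butenolide with 1-OMe and free 8-OH | CC(=O)OCC1=C2/C(=C\[C@@]3(C)CC[C@](OC)(O3)[C@H](C)C[C@@H]2O)OC1=O | intermediate
22 | (S)-3-chloro-2-hydroxy-2-methylpropanoic acid | OC(=O)[C@](C)(O)CCl | starting material
23 | trimethylsilyl (S)-3-chloro-2-methyl-2-[(trimethylsilyl)oxy]propanoate | C[Si](C)(C)OC(=O)[C@](C)(O[Si](C)(C)C)CCl | intermediate
24 | (R)-3-chloro-2-methyl-2-[(trimethylsilyl)oxy]propanoyl chloride | O=C(Cl)[C@](C)(O[Si](C)(C)C)CCl | intermediate
25 | 1-O-methyl, 2′-O-trimethylsilyl derivative of the target | CC(=O)OCC1=C2/C(=C\[C@@]3(C)CC[C@](OC)(O3)[C@H](C)C[C@@H]2OC(=O)[C@](C)(O[Si](C)(C)C)CCl)OC1=O | intermediate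
26 | CNP0414417.1 | CC(=O)OCC1=C2/C(=C\[C@@]3(C)CC[C@](O)(O3)[C@H](C)C[C@@H]2OC(=O)[C@](C)(O)CCl)OC1=O | target

**Totals.** 14 steps in total; the longest linear sequence is 14 steps (1 → 26).

**Steps most likely to fail**

1. Step 7 (Proposed new method). Protodesilylation of the siloxyallene to the enone, or loss of the allene helicity before ring closure, would erode C4. The fallback uses known chemistry and sets out from 12. The siloxyallene is opened and acylated first (TBAT, acrylic anhydride, THF, −78 °C) to the allenyl acrylate F1. Iodoetherification (N-iodosuccinimide, MeOH, CH2Cl2, −40 °C) then adds the C1 carbonyl oxygen and iodine anti across C4=C5, methanol capturing the oxocarbenium ion, to give the 5-iodo enol acrylate methyl ketal F2. Palladium-catalysed hydrodeiodination (Pd(PPh3)4, Bu3SnH, THF) removes the iodine with retention of the alkene geometry and returns to the route at 15.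

2. Step 6. Migration of the silylene to the new tertiary alkoxide, enolisation of 8 by vinyllithium, or a stepwise fragmentation–recombination that loses the helicity may compete with the concerted shift. The fallback sets out from 8 and avoids any alkoxide at the rearrangement stage. Cerium chloride-promoted addition of vinylmagnesium bromide gives the isolated vinyl carbinol F3, and TMSCl/imidazole gives its trimethylsilyl ether F4. A neutral thermal siloxy-Cope rearrangement (toluene, sealed tube, 180 °C) gives the C1 trimethylsilyl enol ether F5. Selective hydrolysis of this more labile enol ether (citric acid, MeOH/H2O, 0 °C) returns to the route at 12.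

3. Step 8. Expulsion of the β-oxygen at C4 from the ammonium enolate (retro-oxa-Michael), or C-acylation, may compete with O-acylation. The fallback sets out from 13. Et3N·3HF removes the silylene to give the α-ketol F6 (C6 ketone, C7 hydroxyl), and Dess–Martin oxidation gives the 1,2-diketone F7. Soft enolisation away from the silyloxy-bearing C8 with O-acylation (acryloyl chloride, Et3N, CH2Cl2, −78 °C) returns to the route at 17, bypassing steps 9 and 10.

**Further compounds**

F1 | step 7 | allenyl acrylate of 12 with O7 di-tert-butylfluorosilyl ether | C[C@@H]1C[C@H](O[Si](C)(C)C(C)(C)C)[C@@H](O[Si](F)(C(C)(C)C)C(C)(C)C)C(OC(=O)C=C)=[C@]=C(C)CCC1=O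
F2 | step 7 | 5-iodo analogue of 15 | C=CC(=O)O/C2=C(I)/[C@@]1(C)CC[C@](OC)(O1)[C@H](C)C[C@H](O[Si](C)(C)C(C)(C)C)[C@H]2O[Si](F)(C(C)(C)C)C(C)(C)C
F3 | step 6 | tertiary vinyl carbinol from 8 (vinyl cis to propynyl) | C[C@@H]1C[C@H](O[Si](C)(C)C(C)(C)C)[C@H]2O[Si](C(C)(C)C)(C(C)(C)C)O[C@@]2(C#CC)[C@]1(O)C=C
F4 | step 6 | trimethylsilyl ether of F3 | C[C@@H]1C[C@H](O[Si](C)(C)C(C)(C)C)[C@H]2O[Si](C(C)(C)C)(C(C)(C)C)O[C@@]2(C#CC)[C@]1(O[Si](C)(C)C)C=C
F5 | step 6 | C1 trimethylsilyl enol ether of 12 | C[C@@H]1C[C@H](O[Si](C)(C)C(C)(C)C)[C@H]2O[Si](C(C)(C)C)(C(C)(C)C)OC2=[C@@]=C(C)CC=C1O[Si](C)(C)C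
F6 | step 8 | bridged methyl ketal α-ketol (C6 ketone, C7 hydroxyl, 8-OTBS) | O=C2C[C@@]1(C)CC[C@](OC)(O1)[C@H](C)C[C@H](O[Si](C)(C)C(C)(C)C)[C@H]2O
F7 | step 8 | bridged methyl ketal 6,7-diketone (8-OTBS) | O=C2C[C@@]1(C)CC[C@](OC)(O1)[C@H](C)C[C@H](O[Si](C)(C)C(C)(C)C)C2=O
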